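Rings A and B are taken apart together across the ring-fusion bond C5–C10 and the C6–C7 bond of ring B (labdane numbering), which unravels the trans-decalin to an acyclic dienyne. In the key step 9-BBN converts the terminal alkyne (C5, C6) into an E alkenylborane that adds intramolecularly, as a Diels–Alder dienophile, to the 1-alkoxy-2-silyloxy diene C7=C8–C9=C10; oxidation then gives the bicyclic C6 alcohol. One operation closes both carbocycles and sets C5, C6 and quaternary C10, exploiting that ring B carries oxygen on C6, C7 and C8 and hydrogen on C9, the pattern a cyclohexenyl silyl enol ether delivers. A removable chiral ether on the diene oxygen fixes the absolute configuration.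

Key step: step 7

Remark on the chemistry: locants C1 to C20 follow labdane numbering (C4 gem-dimethyl, C10 angular methyl C20, C17 the methyl on C8, C11 to C16 the side chain); 11 and 23 are drawn open-chain although they can sit as cyclic hemiketal or lactol; the (R) auxiliary is chosen from the facial model given in step 7.

Step 1
Reactants: 1 2,2-dimethylpent-4-enal
Product: 2 3,3-dimethylhex-5-en-1-yne
Conditions: dimethyl (1-diazo-2-oxopropyl)phosphonate, K2CO3, MeOH, 0 °C → rt
Reagents that add atoms: dimethyl (1-diazo-2-oxopropyl)phosphonate (Ohira–Bestmann reagent), CC(=O)C(=[N+]=[N-])P(=O)(OC)OC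
Why: Seyferth–Gilbert homologation in its Ohira–Bestmann form should turn the non-enolisable aldehyde into the terminal alkyne under mild base without touching the alkene.

Step 2
Reactants: 3 3-acetyloxolan-2-one (2-acetylbutyrolactone)
Product: 4 (E)-1-(2-oxooxolan-3-ylidene)ethyl trifluoromethanesulfonate
Conditions: Tf2O, aq. Me4NOH, toluene, 0 °C
Reagents that add atoms: triflic anhydride, O=S(=O)(OS(=O)(=O)C(F)(F)F)C(F)(F)F
Why: O-triflation of the β-keto lactone enolate with a non-chelating ammonium counter-ion should give the dipole-minimised E enol triflate (triflate oxygen anti to the lactone carbonyl), which fixes the later C9=C10 geometry.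

Step 3
Reactants: 2 3,3-dimethylhex-5-en-1-yne; 4 (E)-1-(2-oxooxolan-3-ylidene)ethyl trifluoromethanesulfonate
Product: 6 (E)-3-(6,6-dimethyloct-7-yn-2-ylidene)oxolan-2-one, via alkylborane 5 (not isolated)
Conditions: 9-BBN, THF, 0 °C → rt; then 4, Pd(dppf)Cl2 (cat.), AsPh3, Cs2CO3, DMF/H2O, rt
Reagents that add atoms: none
Why: 9-BBN hydroborates the unhindered terminal alkene in preference to the neopentyl-type alkyne, and the B-alkyl Suzuki–Miyaura coupling with the enol triflate proceeds with retention of the alkene geometry.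

Step 4
Reactants: 7 (R)-1-(4-methoxyphenyl)ethanol; 8 tributyl(iodomethyl)stannane
Product: 9 tributyl{[(1R)-1-(4-methoxyphenyl)ethoxy]methyl}stannane
Conditions: KH, THF, 0 °C; then 8, rt
Reagents that add atoms: none
Why: Williamson ether synthesis of the potassium alkoxide with the primary iodide gives the α-alkoxymethylstannane without touching the stereocenter.

Step 5
Reactants: 6 (E)-3-(6,6-dimethyloct-7-yn-2-ylidene)oxolan-2-one; 9 tributyl{[(1R)-1-(4-methoxyphenyl)ethoxy]methyl}stannane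
Product: 11 (E)-3-(2-hydroxyethyl)-1-[(1R)-1-(4-methoxyphenyl)ethoxy]-4,8,8-trimethyldec-3-en-9-yn-2-one, via alkoxymethyllithium 10 (not isolated)
Conditions: 9 (2.3 equiv), n-BuLi (2.2 equiv), THF, −78 °C; then 6, −78 °C; aq. NH4Cl
Reagents that add atoms: none
Why: Tin–lithium exchange gives the α-alkoxymethyllithium, which should add once to the lactone carbonyl (the lithium lactolate persists at −78 °C and the tetrasubstituted alkylidene blocks conjugate addition), one further equivalent being spent on the alkyne C–H.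

Step 6
Reactants: 11 (E)-3-(2-hydroxyethyl)-1-[(1R)-1-(4-methoxyphenyl)ethoxy]-4,8,8-trimethyldec-3-en-9-yn-2-one
Product: 12 (1Z,3E)-2-(tert-butyldimethylsilyloxy)-3-[2-(tert-butyldimethylsilyloxy)ethyl]-1-[(1R)-1-(4-methoxyphenyl)ethoxy]-4,8,8-trimethyldeca-1,3-dien-9-yne
Conditions: TBSOTf (2.5 equiv), Et3N, CH2Cl2, −78 → 0 °C
Reagents that add atoms: tert-butyldimethylsilyl triflate, CC(C)(C)[Si](C)(C)OS(=O)(=O)C(F)(F)F
Why: Soft enolisation with silyl triflate and amine should silylate the primary alcohol and the more acidic alkoxy-bearing α' position, giving the Z enol ether (silyloxy and alkoxy cis) and so the 1-alkoxy-2-silyloxy diene with the E tetrasubstituted alkene untouched.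

Step 7
Reactants: 12 (1Z,3E)-2-(tert-butyldimethylsilyloxy)-3-[2-(tert-butyldimethylsilyloxy)ethyl]-1-[(1R)-1-(4-methoxyphenyl)ethoxy]-4,8,8-trimethyldeca-1,3-dien-9-yne
Product: 15 (5R,6S,7S,10R)-8,12-bis(tert-butyldimethylsilyloxy)-7-[(1R)-1-(4-methoxyphenyl)ethoxy]-13,14,15,16,17-pentanorlabd-8-en-6-ol, via alkenylborane 13 (not isolated), via cycloadduct borane 14 (not isolated)
Conditions: 9-BBN (1.05 equiv), THF, 0 °C → rt; then 65 °C; then 30% H2O2, aq. NaOAc, 0 °C → rt
Reagents that add atoms: hydrogen peroxide, OO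
Why: Anti-Markovnikov syn-hydroboration of the hindered terminal alkyne gives the E alkenyl-9-BBN 13, whose vacant boron p orbital lowers the LUMO so that it adds across C7 and C10 of the electron-rich diene in a concerted, asynchronous [4+2] cycloaddition; the closest known reaction type is the Diels–Alder reaction of alkenyl-9-BBN dienophiles with 1,3-dienes followed by oxidation, run here intramolecularly. Ring A closes through the C5–C10 bond over the four-carbon tether (six-membered, chair-like, C4 exo) and ring B closes as the new cyclohexene through C5–C10 and C6–C7. C10 and C5 should come out trans because the tether sits outside on the E diene terminus and exo on the dienophile, C6 follows from the E alkene with boron endo and is kept in the oxidation (retention), and C7 follows from the Z enol ether and is corrected in step 12. The absolute sense is set by the (R)-1-(4-methoxyphenyl)ethyl ether, which lies s-trans on the enol ether with its C–H in the diene plane, so that the dienophile passes the methyl and not the aryl group. The step needs chemoselective hydroboration (the enol ether and the tetrasubstituted alkene are too hindered for 9-BBN), endo selectivity (boron–diene secondary interaction and the gem-dimethyl-biased tether) and facial selectivity (the auxiliary; the minor diastereomer should be separable by chromatography).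

Step 8
Reactants: 15 (5R,6S,7S,10R)-8,12-bis(tert-butyldimethylsilyloxy)-7-[(1R)-1-(4-methoxyphenyl)ethoxy]-13,14,15,16,17-pentanorlabd-8-en-6-ol
Product: 16 (5R,6S,7S,10R)-6,8,12-tris(tert-butyldimethylsilyloxy)-7-[(1R)-1-(4-methoxyphenyl)ethoxy]-13,14,15,16,17-pentanorlabd-8-ene
Conditions: TBSOTf, 2,6-lutidine, CH2Cl2, −78 → 0 °C
Reagents that add atoms: tert-butyldimethylsilyl triflate, CC(C)(C)[Si](C)(C)OS(=O)(=O)C(F)(F)F
Why: Silyl ether formation with the triflate and a hindered pyridine base should protect the hindered equatorial C6 alcohol without harming the silyl enol ether.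

Step 9
Reactants: 16 (5R,6S,7S,10R)-6,8,12-tris(tert-butyldimethylsilyloxy)-7-[(1R)-1-(4-methoxyphenyl)ethoxy]-13,14,15,16,17-pentanorlabd-8-ene
Product: 17 (5R,6S,7S,9S,10R)-6,12-bis(tert-butyldimethylsilyloxy)-7-[(1R)-1-(4-methoxyphenyl)ethoxy]-13,14,15,16,17-pentanorlabdan-8-one
Conditions: TBAF (1.05 equiv), AcOH, THF, −78 °C
Reagents that add atoms: none
Why: Fluoride cleaves the silyl enol ether far faster than the alkyl silyl ethers, and protonation of the enolate at C9 from the face opposite the C10 methyl should give the equatorial side chain, which is also the thermodynamic epimer.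

Step 10
Reactants: 17 (5R,6S,7S,9S,10R)-6,12-bis(tert-butyldimethylsilyloxy)-7-[(1R)-1-(4-methoxyphenyl)ethoxy]-13,14,15,16,17-pentanorlabdan-8-one
Product: 18 (5R,6S,7R,9S,10S)-6,12-bis(tert-butyldimethylsilyloxy)-7-[(1R)-1-(4-methoxyphenyl)ethoxy]-13,14,15,16-tetranorlabd-8(17)-ene
Conditions: Cp2TiMe2, toluene/THF, 65 °C, dark
Reagents that add atoms: dimethyltitanocene, [CH3-].[CH3-].[Ti+4].[cH-]1cccc1.[cH-]1cccc1
Why: Petasis methylenation converts the hindered, enolisable ketone into the exocyclic alkene under non-basic conditions, so C7 and C9 should not epimerise (descriptors at C7 and C10 change by priority only).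

Step 11
Reactants: 18 (5R,6S,7R,9S,10S)-6,12-bis(tert-butyldimethylsilyloxy)-7-[(1R)-1-(4-methoxyphenyl)ethoxy]-13,14,15,16-tetranorlabd-8(17)-ene
Product: 19 (5R,6S,7R,9S,10S)-6,12-bis(tert-butyldimethylsilyloxy)-13,14,15,16-tetranorlabd-8(17)-en-7-ol
Conditions: DDQ, CH2Cl2/pH 7 buffer, 0 °C
Reagents that add atoms: none
Why: Oxidative cleavage of the electron-rich p-methoxybenzyl-type ether with DDQ frees the axial allylic C7 alcohol and removes the auxiliary as 4'-methoxyacetophenone.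

Step 12
Reactants: 19 (5R,6S,7R,9S,10S)-6,12-bis(tert-butyldimethylsilyloxy)-13,14,15,16-tetranorlabd-8(17)-en-7-ol
Product: 20 (5R,6S,7S,9S,10S)-6,12-bis(tert-butyldimethylsilyloxy)-13,14,15,16-tetranorlabd-8(17)-en-7-yl acetate
Conditions: PPh3, DIAD, AcOH, toluene, 0 °C → rt
Reagents that add atoms: acetic acid, CC(=O)O
Why: Mitsunobu reaction of the axial allylic alcohol with acetic acid should proceed by SN2 inversion and place the acetate equatorial, with the C7 configuration of the target.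

Step 13
Reactants: 20 (5R,6S,7S,9S,10S)-6,12-bis(tert-butyldimethylsilyloxy)-13,14,15,16-tetranorlabd-8(17)-en-7-yl acetate
Product: 21 (5R,6S,7R,8R,9S,10R)-6,12-bis(tert-butyldimethylsilyloxy)-8-hydroxy-13,14,15,16-tetranorlabdan-7-yl acetate
Conditions: Co(acac)2 (cat.), PhSiH3, O2 (1 atm), THF, rt
Reagents that add atoms: dioxygen, O=O
Why: Mukaiyama hydration (cobalt-hydride hydrogen atom transfer to the CH2 terminus, then O2 capture) gives the Markovnikov tertiary alcohol, and the C8 radical should be trapped from the equatorial side away from the syn-axial C10 methyl, leaving the new methyl axial and the hydroxyl equatorial.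

Step 14
Reactants: 21 (5R,6S,7R,8R,9S,10R)-6,12-bis(tert-butyldimethylsilyloxy)-8-hydroxy-13,14,15,16-tetranorlabdan-7-yl acetate
Product: 22 (5R,6S,7R,8R,9S,10R)-6-(tert-butyldimethylsilyloxy)-8,12-dihydroxy-13,14,15,16-tetranorlabdan-7-yl acetate
Conditions: HF·pyridine, pyridine, THF, 0 °C
Reagents that add atoms: none
Why: Selective desilylation with buffered HF·pyridine should remove the primary silyl ether while the hindered secondary C6 silyl ether stays.

Step 15
Reactants: 22 (5R,6S,7R,8R,9S,10R)-6-(tert-butyldimethylsilyloxy)-8,12-dihydroxy-13,14,15,16-tetranorlabdan-7-yl acetate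
Product: 23 (5R,6S,7R,8R,9S,10R)-6-(tert-butyldimethylsilyloxy)-8-hydroxy-12-oxo-13,14,15,16-tetranorlabdan-7-yl acetate
Conditions: (COCl)2, DMSO, CH2Cl2, −78 °C; then Et3N
Reagents that add atoms: none
Why: Swern oxidation forms the aldehyde at −78 °C, and the tertiary C8 alcohol can close to the lactol only after the oxidant is spent, so no lactone should form.

Step 16
Reactants: 23 (5R,6S,7R,8R,9S,10R)-6-(tert-butyldimethylsilyloxy)-8-hydroxy-12-oxo-13,14,15,16-tetranorlabdan-7-yl acetate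
Product: 24 (5R,6S,7R,8R,9S,10R,12Z)-6-(tert-butyldimethylsilyloxy)-8-hydroxy-13-iodo-14,15-dinorlabd-12-en-7-yl acetate
Conditions: EtPPh3I, n-BuLi, THF, rt; I2, −78 °C; NaHMDS, −78 °C; then 23, −78 → −20 °C
Reagents that add atoms: ethyltriphenylphosphonium iodide, CC[P+](c1ccccc1)(c1ccccc1)c1ccccc1.[I-]; iodine, II
Why: Stork–Zhao-type Wittig olefination with the α-iodoethylidene ylide should give the Z trisubstituted vinyl iodide (iodine cis to C11), the lactol opening under the basic conditions.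

Step 17
Reactants: 24 (5R,6S,7R,8R,9S,10R,12Z)-6-(tert-butyldimethylsilyloxy)-8-hydroxy-13-iodo-14,15-dinorlabd-12-en-7-yl acetate
Product: 25 (5R,6S,7R,8R,9S,10R,12Z)-6-(tert-butyldimethylsilyloxy)-8-hydroxylabda-12,14-dien-7-yl acetate
Conditions: CH2=CHSnBu3, Pd(PPh3)4 (cat.), CuI, DMF, 40 °C
Reagents that add atoms: tributyl(vinyl)stannane, C=C[Sn](CCCC)(CCCC)CCCC
Why: Stille coupling of the vinyl iodide with the vinylstannane proceeds with retention of alkene geometry under neutral conditions that spare the acetate.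

Step 18
Reactants: 25 (5R,6S,7R,8R,9S,10R,12Z)-6-(tert-butyldimethylsilyloxy)-8-hydroxylabda-12,14-dien-7-yl acetate
Product: 26 (5R,6S,7R,8R,9S,10R,12Z)-6,8-dihydroxylabda-12,14-dien-7-yl acetate (CNP0225877.2)
Conditions: HF·pyridine, pyridine, THF, rt
Reagents that add atoms: none
Why: Fluoride-mediated desilylation under buffered, weakly acidic conditions should free the C6 alcohol without acetyl migration or isomerisation of the Z diene.

Compound list
1 | 2,2-dimethylpent-4-enal | O=CC(C)(C)CC=C | starting material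
2 | 3,3-dimethylhex-5-en-1-yne | C#CC(C)(C)CC=C | intermediate
3 | 3-acetyloxolan-2-one (2-acetylbutyrolactone, racemic) | CC(=O)C1CCOC1=O | starting material
4 | (E)-1-(2-oxooxolan-3-ylidene)ethyl trifluoromethanesulfonate | C/C(OS(=O)(=O)C(F)(F)F)=C1/CCOC1=O | intermediate
5 | 9-(4,4-dimethylhex-5-yn-1-yl)-9-borabicyclo[3.3.1]nonane | C#CC(C)(C)CCCB1C2CCCC1CCC2 | intermediate
6 | (E)-3-(6,6-dimethyloct-7-yn-2-ylidene)oxolan-2-one | C/C(CCCC(C)(C)C#C)=C1/CCOC1=O | intermediate
7 | (R)-1-(4-methoxyphenyl)ethanol | C[C@@H](O)c1ccc(OC)cc1 | starting material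
8 | tributyl(iodomethyl)stannane | CCCC[Sn](CCCC)(CCCC)CI | starting material
9 | tributyl{[(1R)-1-(4-methoxyphenyl)ethoxy]methyl}stannane | CCCC[Sn](CCCC)(CCCC)CO[C@H](C)c1ccc(OC)cc1 | intermediate
10 | {[(1R)-1-(4-methoxyphenyl)ethoxy]methyl}lithium | [Li]CO[C@H](C)c1ccc(OC)cc1 | intermediate
11 | (E)-3-(2-hydroxyethyl)-1-[(1R)-1-(4-methoxyphenyl)ethoxy]-4,8,8-trimethyldec-3-en-9-yn-2-one | C/C(CCCC(C)(C)C#C)=C(/CCO)C(=O)CO[C@H](C)c1ccc(OC)cc1 | intermediate
12 | (1Z,3E)-2-(tert-butyldimethylsilyloxy)-3-[2-(tert-butyldimethylsilyloxy)ethyl]-1-[(1R)-1-(4-methoxyphenyl)ethoxy]-4,8,8-trimethyldeca-1,3-dien-9-yne | C#CC(C)(C)CCC/C(C)=C(CCO[Si](C)(C)C(C)(C)C)/C(O[Si](C)(C)C(C)(C)C)=C/O[C@H](C)c1ccc(OC)cc1 | intermediate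
13 | 9-[(1E,7E,9Z)-9-(tert-butyldimethylsilyloxy)-8-[2-(tert-butyldimethylsilyloxy)ethyl]-10-[(1R)-1-(4-methoxyphenyl)ethoxy]-3,3,7-trimethyldeca-1,7,9-trien-1-yl]-9-borabicyclo[3.3.1]nonane | C1CCC2CCCC1B2/C=C/C(C)(C)CCC/C(C)=C(CCO[Si](C)(C)C(C)(C)C)/C(O[Si](C)(C)C(C)(C)C)=C/O[C@H](C)c1ccc(OC)cc1 | intermediate
14 | (5R,6S,7S,10R)-6-(9-borabicyclo[3.3.1]nonan-9-yl)-8,12-bis(tert-butyldimethylsilyloxy)-7-[(1R)-1-(4-methoxyphenyl)ethoxy]-13,14,15,16,17-pentanorlabd-8-ene | CC(C)(C)[Si](C)(C)OCCC1=C(O[Si](C)(C)C(C)(C)C)[C@@H](O[C@H](C)c3ccc(OC)cc3)[C@@H](B4C5CCCC4CCC5)[C@@H]2C(C)(C)CCC[C@]21C | intermediate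
15 | (5R,6S,7S,10R)-8,12-bis(tert-butyldimethylsilyloxy)-7-[(1R)-1-(4-methoxyphenyl)ethoxy]-13,14,15,16,17-pentanorlabd-8-en-6-ol | CC(C)(C)[Si](C)(C)OCCC1=C(O[Si](C)(C)C(C)(C)C)[C@@H](O[C@H](C)c3ccc(OC)cc3)[C@@H](O)[C@@H]2C(C)(C)CCC[C@]21C | intermediate
16 | (5R,6S,7S,10R)-6,8,12-tris(tert-butyldimethylsilyloxy)-7-[(1R)-1-(4-methoxyphenyl)ethoxy]-13,14,15,16,17-pentanorlabd-8-ene | CC(C)(C)[Si](C)(C)OCCC1=C(O[Si](C)(C)C(C)(C)C)[C@@H](O[C@H](C)c3ccc(OC)cc3)[C@@H](O[Si](C)(C)C(C)(C)C)[C@@H]2C(C)(C)CCC[C@]21C | intermediate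
17 | (5R,6S,7S,9S,10R)-6,12-bis(tert-butyldimethylsilyloxy)-7-[(1R)-1-(4-methoxyphenyl)ethoxy]-13,14,15,16,17-pentanorlabdan-8-one | CC(C)(C)[Si](C)(C)OCC[C@@H]1C(=O)[C@@H](O[C@H](C)c3ccc(OC)cc3)[C@@H](O[Si](C)(C)C(C)(C)C)[C@@H]2C(C)(C)CCC[C@]21C | intermediate
18 | (5R,6S,7R,9S,10S)-6,12-bis(tert-butyldimethylsilyloxy)-7-[(1R)-1-(4-methoxyphenyl)ethoxy]-13,14,15,16-tetranorlabd-8(17)-ene | CC(C)(C)[Si](C)(C)OCC[C@@H]1C(=C)[C@@H](O[C@H](C)c3ccc(OC)cc3)[C@@H](O[Si](C)(C)C(C)(C)C)[C@@H]2C(C)(C)CCC[C@]21C | intermediate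
19 | (5R,6S,7R,9S,10S)-6,12-bis(tert-butyldimethylsilyloxy)-13,14,15,16-tetranorlabd-8(17)-en-7-ol (axial 7-OH) | CC(C)(C)[Si](C)(C)OCC[C@@H]1C(=C)[C@@H](O)[C@@H](O[Si](C)(C)C(C)(C)C)[C@@H]2C(C)(C)CCC[C@]21C | intermediate
20 | (5R,6S,7S,9S,10S)-6,12-bis(tert-butyldimethylsilyloxy)-13,14,15,16-tetranorlabd-8(17)-en-7-yl acetate (equatorial 7-OAc) | CC(C)(C)[Si](C)(C)OCC[C@@H]1C(=C)[C@H](OC(C)=O)[C@@H](O[Si](C)(C)C(C)(C)C)[C@@H]2C(C)(C)CCC[C@]21C | intermediate
21 | (5R,6S,7R,8R,9S,10R)-6,12-bis(tert-butyldimethylsilyloxy)-8-hydroxy-13,14,15,16-tetranorlabdan-7-yl acetate | CC(C)(C)[Si](C)(C)OCC[C@@H]1[C@@](C)(O)[C@H](OC(C)=O)[C@@H](O[Si](C)(C)C(C)(C)C)[C@@H]2C(C)(C)CCC[C@]21C | intermediate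
22 | (5R,6S,7R,8R,9S,10R)-6-(tert-butyldimethylsilyloxy)-8,12-dihydroxy-13,14,15,16-tetranorlabdan-7-yl acetate | OCC[C@@H]1[C@@](C)(O)[C@H](OC(C)=O)[C@@H](O[Si](C)(C)C(C)(C)C)[C@@H]2C(C)(C)CCC[C@]21C | intermediate
23 | (5R,6S,7R,8R,9S,10R)-6-(tert-butyldimethylsilyloxy)-8-hydroxy-12-oxo-13,14,15,16-tetranorlabdan-7-yl acetate | O=CC[C@@H]1[C@@](C)(O)[C@H](OC(C)=O)[C@@H](O[Si](C)(C)C(C)(C)C)[C@@H]2C(C)(C)CCC[C@]21C | intermediate
24 | (5R,6S,7R,8R,9S,10R,12Z)-6-(tert-butyldimethylsilyloxy)-8-hydroxy-13-iodo-14,15-dinorlabd-12-en-7-yl acetate | I/C(C)=C\C[C@@H]1[C@@](C)(O)[C@H](OC(C)=O)[C@@H](O[Si](C)(C)C(C)(C)C)[C@@H]2C(C)(C)CCC[C@]21C | intermediate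
25 | (5R,6S,7R,8R,9S,10R,12Z)-6-(tert-butyldimethylsilyloxy)-8-hydroxylabda-12,14-dien-7-yl acetate | C=C/C(C)=C\C[C@@H]1[C@@](C)(O)[C@H](OC(C)=O)[C@@H](O[Si](C)(C)C(C)(C)C)[C@@H]2C(C)(C)CCC[C@]21C | intermediate
26 | (5R,6S,7R,8R,9S,10R,12Z)-6,8-dihydroxylabda-12,14-dien-7-yl acetate (CNP0225877.2) | C=C/C(C)=C\C[C@@H]1[C@@](C)(O)[C@H](OC(C)=O)[C@@H](O)[C@@H]2C(C)(C)CCC[C@]21C | target

Total step count: 18. Longest linear sequence: 16 steps (steps 1, 3 and 5 to 18; steps 2 and 4 make the two side components).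

Steps most likely to fail

1. Step 7. The crowded tetrasubstituted diene may cycloadd so slowly that hydroboration of the enol ether, a second hydroboration of the alkenylborane or a [1,5]-hydrogen shift in the diene competes. The exo transition state may also intervene and give the cis-fused ring system, and the facial bias of the auxiliary may be small. Fallback: from 12, catalytic hydroboration with pinacolborane (Cp2Zr(H)Cl cat., Et3N, 50 °C) should give the isolable (E)-alkenyl pinacolboronate F1. Heating in toluene (130 °C, sealed tube, BHT) then effects a purely thermal intramolecular Diels–Alder reaction to the C6 pinacolboronate cycloadduct F2, whose diastereomers can be separated at leisure. Oxidation with NaBO3·4H2O in THF/H2O returns to 15.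

2. Step 12. The activated allylic alcohol may be attacked in the SN2' sense at the exocyclic CH2, or it may eliminate to a diene, instead of undergoing clean inversion at C7. Fallback: from 19, oxidation with Dess–Martin periodinane gives the exocyclic enone F3. Luche reduction (NaBH4, CeCl3·7H2O, MeOH, −78 °C) should deliver hydride axially and give the equatorial allylic alcohol F4. Acetylation (Ac2O, DMAP, pyridine) then comes back to the route at 20.

3. Step 13. Capture of the C8 radical by oxygen may show poor facial selectivity, or reduction of the intermediate peroxide may be incomplete, and a wrong C8 configuration cannot be corrected later. Fallback: from 20, epoxidation with mCPBA (NaHCO3, CH2Cl2, 0 °C) attacks the exocyclic alkene from the equatorial side, away from the C10 methyl, to give the spiro epoxide F5. LiAlH4 (THF, 0 °C) opens it at the CH2 carbon and also cleaves the acetate, giving the 7,8-diol F6. Acetylation of the secondary alcohol only (Ac2O, DMAP, pyridine) comes back to the route at 21.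

Further compounds
F1 | step 7 | 2-[(1E,7E,9Z)-9-(tert-butyldimethylsilyloxy)-8-[2-(tert-butyldimethylsilyloxy)ethyl]-10-[(1R)-1-(4-methoxyphenyl)ethoxy]-3,3,7-trimethyldeca-1,7,9-trien-1-yl]-4,4,5,5-tetramethyl-1,3,2-dioxaborolane | CC1(C)OB(/C=C/C(C)(C)CCC/C(C)=C(CCO[Si](C)(C)C(C)(C)C)/C(O[Si](C)(C)C(C)(C)C)=C/O[C@H](C)c2ccc(OC)cc2)OC1(C)C
F2 | step 7 | (5R,6S,7S,10R)-8,12-bis(tert-butyldimethylsilyloxy)-7-[(1R)-1-(4-methoxyphenyl)ethoxy]-6-(4,4,5,5-tetramethyl-1,3,2-dioxaborolan-2-yl)-13,14,15,16,17-pentanorlabd-8-ene | CC(C)(C)[Si](C)(C)OCCC1=C(O[Si](C)(C)C(C)(C)C)[C@@H](O[C@H](C)c3ccc(OC)cc3)[C@@H](B4OC(C)(C)C(C)(C)O4)[C@@H]2C(C)(C)CCC[C@]21C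
F3 | step 12 | (5R,6S,9S,10S)-6,12-bis(tert-butyldimethylsilyloxy)-13,14,15,16-tetranorlabd-8(17)-en-7-one | CC(C)(C)[Si](C)(C)OCC[C@@H]1C(=C)C(=O)[C@@H](O[Si](C)(C)C(C)(C)C)[C@@H]2C(C)(C)CCC[C@]21C
F4 | step 12 | (5R,6S,7S,9S,10S)-6,12-bis(tert-butyldimethylsilyloxy)-13,14,15,16-tetranorlabd-8(17)-en-7-ol (equatorial 7-OH) | CC(C)(C)[Si](C)(C)OCC[C@@H]1C(=C)[C@H](O)[C@@H](O[Si](C)(C)C(C)(C)C)[C@@H]2C(C)(C)CCC[C@]21C
F5 | step 13 | (5R,6S,7R,8S,9S,10R)-6,12-bis(tert-butyldimethylsilyloxy)-8,17-epoxy-13,14,15,16-tetranorlabdan-7-yl acetate | CC(C)(C)[Si](C)(C)OCC[C@@H]1[C@]3(CO3)[C@H](OC(C)=O)[C@@H](O[Si](C)(C)C(C)(C)C)[C@@H]2C(C)(C)CCC[C@]21C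
F6 | step 13 | (5R,6S,7R,8R,9S,10R)-6,12-bis(tert-butyldimethylsilyloxy)-13,14,15,16-tetranorlabdane-7,8-diol | CC(C)(C)[Si](C)(C)OCC[C@@H]1[C@@](C)(O)[C@H](O)[C@@H](O[Si](C)(C)C(C)(C)C)[C@@H]2C(C)(C)CCC[C@]21C
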